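Take the percentage point of the charge as your unit: the readings of the two substrates differ by a few points, and the excess asked for is that small gap over their sum.

in all of them: free catalyst 2.7 mol%; impurity 0.30 mM
- birch: left-handed substrate 0.070 M; right-handed substrate 0.070 M; solid reagent 0.80 equiv; run made earlier
- maple: left-handed substrate 0.11 M; right-handed substrate 0.11 M; solid reagent 0.80 equiv; run made earlier
- flask: left-handed substrate 0.050 M; right-handed substrate 0.050 M; solid reagent 0.800 equiv; time 6.0 d

- birch (time / d: right-handed substrate / %, left-handed substrate / %): 0.333: 50, 47; 0.833: 49, 45; 1.67: 45, 41; 2.50: 46, 42; 4.00: 36, 34; 5.00: 35, 28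
- maple (time / d: right-handed substrate / %, left-handed substrate / %): 0.417: 48, 47; 0.625: 48, 44; 1.04: 50, 44; 1.67: 43, 40; 3.00: 44, 41; 5.00: 33, 34

(standard deviation of a reading: 2 percentage points)

- free catalyst is single-handed; left-handed substrate and right-handed substrate are mirror images of each other, charged as a racemate, each of them at the stated concentration
- given per volume of solution although it is solid: solid reagent
- at the start none of the solid reagent is in solution

1. whether the excess of right-handed substrate over left-handed substrate among what is left of the two reaches 90% by 6.0 d (no / yes)
2. the highest excess of right-handed substrate over left-handed substrate among what is left of the two up to 6.0 d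

Two extreme flasks can be solved in your head. In the first, the catalyst takes left-handed substrate and nothing refills it. If one solid reagent consumes one substrate, the solid reagent is the limiting reagent, and spending 0.800 equiv on the left-handed side leaves an excess of 66.7%, less than the 90% wanted. In the second, the substrates interchange instantly and the gap stays zero.

The birch readings lie between the two, with a gap of a few points while material goes. So suppose the gap is a first-order lag: loss on the left-handed side opens it, interchange closes it, and under steady loss it equals loss rate times a time constant. Between its first and last readings the birch run loses 0.0729 d⁻¹ as a fraction of the charge, with a mean gap of 4 percentage points. The gap time, mean gap over loss rate, therefore reads 0.549 d, with the scatter of its readings. The maple run loses 0.0611 d⁻¹, and I assume that this flask keeps the birch gap. The reagent allows a loss of 40.0% of the charge, and that gap over what then remains puts my top near 6.67%.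

The forecast says no and 7%, seeing “a slow and only weakly selective resolution”; its route is a selectivity, mine a lag.

The flask gives no and 6.41%. Its products reach 38.2% at 6.00 d, under the 40.0% the reagent allows. Between 0.600 d and 3.00 d they grow at 0.0857 d⁻¹, so the gap time gives an excess of 6.13% at 3.00 d, where the flask stands at 5.97%.

    free catalyst + right-handed substrate ⇌ catalyst intermediate B (K = 7.60 M⁻¹, k = 0.0230 M⁻¹ s⁻¹)
    free catalyst + impurity → spent catalyst (k = 3.30 M⁻¹ s⁻¹)
    partner + catalyst intermediate A → free catalyst + left-handed product (k = 0.0940 M⁻¹ s⁻¹)
    free catalyst + left-handed substrate ⇌ catalyst intermediate A (K = 4.30 M⁻¹, k = 0.0170 M⁻¹ s⁻¹)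
    left-handed substrate ⇌ right-handed substrate (k = 1.00 × 10⁻⁵ s⁻¹)
    partner + catalyst intermediate B → free catalyst + right-handed product (k = 0.00220 M⁻¹ s⁻¹)
    solid reagent ⇌ partner, rate k7*(cs7 - [partner]) while solid is left; crystals form when [partner] > cs7 (solubility = 32.0 mM, k = 5.70 × 10⁻⁶ s⁻¹)

In the neighbour with 1.1 mol% of free catalyst, products average 0.0329 d⁻¹ over the run, so the gap time, over the two substrates left at the end, gives 2.26%. The computed top there is 2.40%.

(The runs were computed on assumed constants, and the scatter is random.)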